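The data were computed from invented constants; the scatter is artificial.

I want to know how much of the racemate in the flask has reacted by 4.0 h, and what excess of left-handed product stands at 12 min and at 4.0 h.

| flask | left-handed substrate | right-handed substrate | solid reagent | free catalyst | remark | time |
|---|---|---|---|---|---|---|
| amber | 0.83 M | 0.83 M | 0.498 M | 0.57 mM | run made earlier |  |
| teal | 0.83 M | 0.83 M | 0.498 M | 0.90 mM | run made earlier |  |
| blue | 0.83 M | 0.83 M | 0.25 M | 0.41 mM | run made earlier |  |
| flask | 0.83 M | 0.83 M | 0.498 M | 0.41 mM |  | 4.0 h |

| run | time / h | left-handed product / % | right-handed product / % | left-handed substrate / % |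
|---|---|---|---|---|
| amber | 0.500 | 5.0 | 1.6 | 45.3 |
| amber | 1.00 | 7.5 | 1.1 | 43.8 |
| amber | 1.50 | 9.2 | 1.7 | 43.0 |
| amber | 2.00 | 9.0 | 1.2 | 42.6 |
| amber | 2.50 | 8.2 | 1.6 | 42.9 |
| amber | 3.00 | 9.0 | 1.5 | 43.2 |
| teal | 0.500 | 7.5 | 0.3 | 43.0 |
| teal | 1.00 | 10.8 | 1.8 | 41.5 |
| teal | 1.50 | 9.4 | 1.3 | 40.5 |
| teal | 2.00 | 10.7 | 2.3 | 41.0 |
| teal | 2.50 | 10.7 | 2.4 | 41.3 |
| teal | 3.00 | 11.6 | 2.3 | 42.0 |
| blue | 0.250 | 1.1 | 0.3 | 48.6 |
| blue | 0.833 | 3.1 | 1.5 | 48.1 |
| blue | 1.33 | 2.8 | 0.5 | 46.4 |
| blue | 2.50 | 3.3 | 2.0 | 48.2 |
| blue | 3.00 | 2.9 | 1.0 | 47.9 |

(readings scatter by 0.5 percentage points)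

- free catalyst is single-handed; left-handed substrate and right-handed substrate are mirror images of each other, charged as a racemate, each of them at the stated concentration
- solid, in amounts per volume of the solution: solid reagent
- the analysis behind the earlier runs scatters by 0.5 percentage points, standard deviation
- what may be going on: partner -> decomposed reagent; free catalyst + right-handed substrate <-> catalyst intermediate B; solid reagent <-> partner; left-handed substrate <-> right-handed substrate; partner + catalyst intermediate B -> free catalyst + right-handed product; partner + catalyst intermediate A -> free catalyst + left-handed product; free catalyst + left-handed substrate <-> catalyst intermediate A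
- at the start none of the solid reagent is in solution
- an excess is below zero if the other one leads

- excess of left-handed product over right-handed product in the product at 12 min
- excess of left-handed product over right-handed product in the product at 4.0 h
- part of the left-handed substrate and right-handed substrate charged together that has reacted at 4.0 h

What stops the amber run? Its two products together hold at 10.2% from 2.00 h on, while its solid reagent, one per product, has room for 30.0% of the substrates. Left-handed substrate still reads 43.2%. So I treat solid reagent as the limiting reagent, and its balance on the plateau, with dissolved partner used up, reads: charged equals product plus decomposed reagent.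

How is the charge shared? Dissolved partner goes on to product through bound catalyst or decomposes, each route first order in partner, so their ratio should follow the catalyst charge C and not the partner level. So I read off each run its product formed per decomposed reagent formed, per mM of catalyst. Amber reads 0.899 mM⁻¹. Teal, with 13.3% of product, reads 0.889 mM⁻¹. Blue, with less solid, reads 0.933 mM⁻¹.

What does the flask do? I call the mean of these three readings the capture constant a, 0.907 mM⁻¹: product formed per decomposed reagent formed, per mM of catalyst. The flask's captured share of its solid reagent is then f = aC/(1+aC) = 27.1%, so I commit to 8.13% reacted at 4.0 h. Teal's late products read an excess of 65.0%, and with 8.13% of the flask's substrates used I hold that excess at both times.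

The forecast gives 68%, 65% and 8.2%, “so about 8% of the charge reacts”, and unlike me it puts the early excess above the late one.

The flask gives 66.6% at 12 min, 66.0% at 4.0 h, and 8.21% reacted.

    partner → decomposed reagent (k = 3.80 × 10⁻⁴ s⁻¹)
    free catalyst + right-handed substrate ⇌ catalyst intermediate B (K = 10.0 L mol⁻¹, k = 180 L mol⁻¹ s⁻¹)
    solid reagent ⇌ partner, rate k3*(cs3 - [partner]) while solid is left; crystals form when [partner] > cs3 (solubility = 0.350 M, k = 0.0160 s⁻¹)
    left-handed substrate ⇌ right-handed substrate (k = 5.90 × 10⁻⁵ s⁻¹)
    partner + catalyst intermediate B → free catalyst + right-handed product (k = 0.0730 L mol⁻¹ s⁻¹)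
    partner + catalyst intermediate A → free catalyst + left-handed product (k = 3.20 L mol⁻¹ s⁻¹)
    free catalyst + left-handed substrate ⇌ catalyst intermediate A (K = 1.20 L mol⁻¹, k = 29.0 L mol⁻¹ s⁻¹)

At 4.00 h the flask holds 0.362 M of decomposed reagent, which is 72.7% of its solid charge, against 0.136 M of product, and that ratio per mM of its catalyst makes 0.918 mM⁻¹. In the neighbouring flask the free catalyst goes up to 0.0010 M with the same solid, and my a of 0.907 mM⁻¹ gives a captured share of 47.6%, hence 14.3% reacted. That neighbour gives 14.2% reacted at 4.00 h, with 0.264 M of decomposed reagent.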